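## Retrosynthetic overview

1. Numbering (longipinane): C1 ketone, C2 CH2, C3 CH(CH3), C4 and C11 the cyclobutane CH atoms shared with the six-membered ring, C5 the cyclobutane CH bearing C6 (CMe2), C7 (OH), C8 and C9 (angelates), C10 quaternary (CH3). Rings: cyclohexanone C1–C5/C11, cyclobutane C4–C5–C11–C10, cycloheptane C5–C10 closed through C4 or C11.
2. Endgame: angelates ← C8/C9 cis-diol ← OsO4 on a C8=C9 alkene anti to the C7 oxygen; C7 carbinol ← reagent-controlled reduction of a C7 enone ← Wharton transposition of a C7,C8-epoxy C9-ketone.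
3. Key disconnection: C7–C8 and C10–C11 in one operation (Darzens condensation, then enolate alkylation) from a monocyclic cyclohexane carrying a C7 aldehyde, a C9 chloromethyl ketone and a C11 bromide.
4. Enabling feature: C9 lies between C8 and C10, so as a ketone it activates both carbons that must bond. After the Darzens closure C8 is an oxirane carbon and C10 is the only enolizable position. C10 (on C4) and C11 are 1,3 across the cyclohexane ring, and the cis ring fusion holds the C4–C10 bond axial over C11.
5. Ring order: six-membered ring first (enantioselective Diels–Alder, sets C3, C4, C5), then the seven-membered ring (with a temporary oxirane) and the four-membered ring in the key step.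

Key step: step 10

Remarks on the chemistry (assumptions; TBS = tert-butyldimethylsilyl, PMB = 4-methoxybenzyl):
- The enantiomer of the oxazaborolidinium catalyst of step 3 is chosen in a first screen, so as to expose the enone face that gives the product drawn.
- In step 13 the fully substituted C6 is assumed to act as the large group of the C7 ketone.
- Compounds 11–14 are carried as C10 epimers (erased in step 10); 14–16 are carried as both C7/C8 diastereomers (converge at 17).

## Route

Step 1
Reactants: 1 3-hydroxy-2,2-dimethylpropanal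
Product: 2 (E)-6-hydroxy-5,5-dimethylhex-3-en-2-one
Conditions: Ph3P=CHC(O)CH3, toluene, 100 °C
Reagents that add atoms: 1-(triphenylphosphoranylidene)propan-2-one, CC(=O)C=P(c1ccccc1)(c1ccccc1)c1ccccc1
Why: Wittig olefination with a stabilized ylide should give the E enone; the aldehyde cannot enolize and the free hydroxyl is tolerated.

Step 2
Reactants: 2 (E)-6-hydroxy-5,5-dimethylhex-3-en-2-one
Product: 3 (E)-2,6-bis(tert-butyldimethylsilyloxy)-5,5-dimethylhexa-1,3-diene
Conditions: TBSOTf (2.3 equiv), Et3N, CH2Cl2, −78 to 0 °C
Reagents that add atoms: tert-butyldimethylsilyl trifluoromethanesulfonate, CC(C)(C)[Si](C)(C)OS(=O)(=O)C(F)(F)F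
Why: O-silylation of the alcohol and soft enolization of the methyl ketone (the γ-carbon is quaternary, so only the methyl group can be deprotonated) should give the 2-silyloxy diene.

Step 3
Reactants: 3 (E)-2,6-bis(tert-butyldimethylsilyloxy)-5,5-dimethylhexa-1,3-diene; 4 (E)-pent-3-en-2-one
Product: 5 1-[4-(TBS-oxy)-6-methyl-2-(1-(TBS-oxy)-2-methylpropan-2-yl)cyclohex-3-en-1-yl]ethan-1-one (acetyl cis to the C2 side chain; trans to the C6 methyl)
Conditions: o-tolyl oxazaborolidine from α,α-diphenylprolinol activated by HNTf2 (20 mol %; the catalyst antipode that furnishes 5 as drawn), CH2Cl2, −78 to −40 °C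
Reagents that add atoms: none
Why: Enantioselective Diels–Alder reaction in which the 2-silyloxy group and the terminal alkyl group of the diene both direct the acetyl-bearing carbon to the future C4, the endo transition state places acetyl cis to the C5 side chain, the E dienophile keeps the C3 methyl trans to acetyl, and the catalyst sets the absolute configuration.

Step 4
Reactants: 5 the cyclohexene silyl enol ether
Product: 6 4-acetyl-2-bromo-5-methyl-3-[1-(TBS-oxy)-2-methylpropan-2-yl]cyclohexan-1-one (bromine trans to the C3 side chain)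
Conditions: NBS, NaHCO3, THF, −78 to 0 °C
Reagents that add atoms: N-bromosuccinimide, O=C1CCC(=O)N1Br
Why: Electrophilic bromination of the silyl enol ether is regiospecific for the future C11, and bromine should enter anti to the neighbouring C5 side chain.

Step 5
Reactants: 6 the α-bromo ketone
Product: 7 1-[3-bromo-4-hydroxy-6-methyl-2-(1-(TBS-oxy)-2-methylpropan-2-yl)cyclohexyl]ethan-1-one (hydroxyl trans to bromine)
Conditions: NaBH4 (0.35 equiv), CeCl3·7H2O, MeOH/CH2Cl2, −78 °C
Reagents that add atoms: none
Why: Borohydride reduction under Luche conditions should reduce the inductively activated α-bromo ketone faster than the hindered acetyl group, axial hydride delivery giving the trans bromohydrin (this C1 centre is oxidized again in step 18).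

Step 6
Reactants: 7 the bromohydrin
Product: 8 1-[3-bromo-4-(TBS-oxy)-6-methyl-2-(1-(TBS-oxy)-2-methylpropan-2-yl)cyclohexyl]ethan-1-one
Conditions: TBSOTf, 2,6-lutidine, CH2Cl2, −78 °C
Reagents that add atoms: tert-butyldimethylsilyl trifluoromethanesulfonate, CC(C)(C)[Si](C)(C)OS(=O)(=O)C(F)(F)F
Why: Silylation of the secondary alcohol under weakly basic conditions masks the C1 oxygen and prevents oxirane formation from the bromohydrin in later basic steps.

Step 7
Reactants: 8 the bromo ketone bis-silyl ether
Product: 11 2-[3-bromo-4-(TBS-oxy)-2-(1-hydroxy-2-methylpropan-2-yl)-6-methylcyclohexyl]propanal (C10 epimers), via lithium alkoxide adduct 9 (not isolated), via methyl enol ether 10 (not isolated)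
Conditions: Me3SiCH2OMe, s-BuLi, THF, −78 °C, then 8, −78 to −30 °C; KOtBu, 0 to 23 °C; 2 M HCl, THF, 23 °C
Reagents that add atoms: (methoxymethyl)trimethylsilane, COC[Si](C)(C)C; water, O
Why: One-carbon homologation by addition of the α-silyl α-methoxy carbanion, Peterson elimination to the enol ether and acid hydrolysis, which also removes the primary silyl ether while the hindered secondary one should survive; low-temperature addition avoids epimerization of C4.

Step 8
Reactants: 11 the hydroxy aldehyde
Product: 12 1-chloro-3-[3-bromo-4-(TBS-oxy)-2-(1-hydroxy-2-methylpropan-2-yl)-6-methylcyclohexyl]butan-2-ol (epimers at C9 and C10)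
Conditions: ClCH2I, MeLi·LiBr (3 equiv), THF, −78 °C; AcOH quench at −78 °C
Reagents that add atoms: chloroiodomethane, ClCI
Why: Chloromethyllithium, generated in situ by iodine–lithium exchange, adds to the aldehyde to give the chlorohydrin; the cold acidic quench prevents oxirane closure.

Step 9
Reactants: 12 the chlorohydrin diol
Product: 13 2-[6-bromo-5-(TBS-oxy)-2-(4-chloro-3-oxobutan-2-yl)-3-methylcyclohexyl]-2-methylpropanal (C10 epimers)
Conditions: Dess–Martin periodinane (3 equiv), NaHCO3, CH2Cl2, 0 to 23 °C
Reagents that add atoms: none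
Why: Dess–Martin oxidation of both hydroxyls gives the chloromethyl ketone and the neopentyl aldehyde under non-basic conditions that leave the bromide untouched.

Step 10
Reactants: 13 the chloromethyl ketone aldehyde
Product: 15 1-(TBS-oxy)-7,8-epoxylongipinan-9-one (oxirane cis-fused; both faces), via bicyclic epoxy ketone bromide 14 (not isolated)
Conditions: KN(SiMe3)2 (2.4 equiv), THF (0.005 M), −78 °C, 1 h, then 23 °C
Reagents that add atoms: none
Why: Proposed new method: KN(SiMe3)2 first removes the most acidic proton (ClCH2, C8), the chloro enolate adds to the non-enolizable C7 aldehyde and the alkoxide closes the oxirane (intramolecular Darzens condensation), after which C8 cannot enolize and the second equivalent of base generates the only possible enolate, at C10, which displaces the C11 bromide. The closest known reactions are the Darzens synthesis of epoxy ketones and the closure of bridged cyclobutanes by alkylation of a ketone enolate with a ring sulfonate or halide across a cis ring fusion; their combination in one flask, with the oxirane acting as the blocking group for C8, is new. Ring closures: the seven-membered ring by aldol addition of C8 to C7, the oxirane by 3-exo-tet O-alkylation, the four-membered ring by 4-exo-tet C-alkylation. Stereocontrol: C11 by SN2 inversion of the bromide that step 4 placed trans to the C5 side chain; C10 by the seven-membered ring, which keeps C9 on the side away from the C1–C3 bridge so that the methyl group ends up syn to it; C7/C8 only as a cis-fused oxirane, either face being acceptable because both converge on enone 17. The selectivity needed is C-alkylation through C10 rather than through C8 (which would give a bicyclo[3.3.1]nonane); it is secured by the order of events, since aldol addition at −78 °C is far faster than displacement of a secondary bromide, and HBr elimination is excluded because the equatorial bromide has no antiperiplanar hydrogen in the chair that holds C4–C10 axial.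

Step 11
Reactants: 15 the tricyclic epoxy ketone
Product: 16 1-(TBS-oxy)longipin-8-en-7-ol (C7 epimers)
Conditions: N2H4·H2O, AcOH (cat.), MeOH, 0 to 23 °C
Reagents that add atoms: none
Why: Wharton transposition: hydrazone formation at C9, oxirane opening and loss of N2 should give the C8=C9 alkene and the C7 allylic alcohol from both oxirane diastereomers.

Step 12
Reactants: 16 the allylic alcohol mixture
Product: 17 1-(TBS-oxy)longipin-8-en-7-one
Conditions: Dess–Martin periodinane, NaHCO3, CH2Cl2, 23 °C
Reagents that add atoms: none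
Why: Dess–Martin oxidation converts both C7 epimers into one enone.

Step 13
Reactants: 17 the enone
Product: 18 1-(TBS-oxy)longipin-8-en-7-ol (single C7 epimer; hydroxyl on the ring face that looks toward C4)
Conditions: (S)-Me-CBS oxazaborolidine (1 equiv), BH3·SMe2, THF, −30 °C
Reagents that add atoms: none
Why: Corey–Bakshi–Shibata reduction: the cage is nearly mirror-symmetric around C7, so the substrate offers no facial bias and the catalyst should set C7, delivering hydride from the C11 side with C6 as the large group (1,2-reduction only).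

Step 14
Reactants: 18 the allylic alcohol
Product: 19 7-(PMB-oxy)-1-(TBS-oxy)longipin-8-ene
Conditions: NaH, 4-methoxybenzyl chloride, Bu4NI (cat.), DMF, 0 to 23 °C
Reagents that add atoms: 4-methoxybenzyl chloride, COc1ccc(CCl)cc1
Why: Williamson etherification protects C7–OH with a group that is removed oxidatively at the end, orthogonal to the silyl ether and the angelates.

Step 15
Reactants: 19 the allylic PMB ether
Product: 20 7-(PMB-oxy)-1-(TBS-oxy)longipinane-8,9-diol (8,9-cis; both trans to the C7 oxygen)
Conditions: OsO4 (10 mol %), N-methylmorpholine N-oxide, acetone/H2O, 23 °C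
Reagents that add atoms: osmium tetroxide (catalytic carrier of the two oxygen atoms), O=[Os](=O)(=O)=O; N-methylmorpholine N-oxide (stoichiometric oxygen source), C[N+]1([O-])CCOCC1
Why: Upjohn dihydroxylation: syn addition on the face anti to the allylic C7 ether oxygen (the usual sense for osmylation of allylic ethers) should set C8 and C9, both oxygens on the face that looks toward C11.

Step 16
Reactants: 20 the diol; 21 angelic acid (two molecules are incorporated, one for each hydroxyl)
Product: 22 8,9-bis(angeloyloxy)-7-(PMB-oxy)-1-(TBS-oxy)longipinane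
Conditions: 21 (5 equiv), 2,4,6-trichlorobenzoyl chloride (5 equiv), Et3N, toluene, 23 °C; then 20, DMAP, toluene, 80 °C
Reagents that add atoms: angelic acid (the second molecule of 21, which supplies the second angeloyl group), C/C=C(/C)C(=O)O
Why: Yamaguchi esterification through the mixed anhydride, used in excess so that one molecule of angelic acid is delivered to each of the two hindered secondary hydroxyls, should give the bis-ester without Z to E isomerization of the angelate.

Step 17
Reactants: 22 the bis-angelate
Product: 23 8,9-bis(angeloyloxy)-7-(PMB-oxy)longipinan-1-ol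
Conditions: HF·pyridine, pyridine, THF, 0 to 23 °C
Reagents that add atoms: none
Why: Fluoride-mediated desilylation under buffered acidic conditions frees C1–OH without acyl migration or ester cleavage.

Step 18
Reactants: 23 the C1 alcohol
Product: 24 8,9-bis(angeloyloxy)-7-(PMB-oxy)longipinan-1-one
Conditions: Dess–Martin periodinane, NaHCO3, CH2Cl2, 23 °C
Reagents that add atoms: none
Why: Dess–Martin oxidation gives the C1 ketone; C11 is a bridgehead and cannot epimerize.

Step 19
Reactants: 24 the PMB ether
Product: 25 8,9-bis(angeloyloxy)-7-hydroxylongipinan-1-one (target)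
Conditions: DDQ, CH2Cl2/pH 7 buffer, 0 °C
Reagents that add atoms: none
Why: Oxidative cleavage of the PMB ether under neutral conditions liberates C7–OH and leaves the angelates and the strained β-keto cyclobutane untouched.

## Compound list

1 | 3-hydroxy-2,2-dimethylpropanal | OCC(C)(C)C=O | starting material
2 | (E)-6-hydroxy-5,5-dimethylhex-3-en-2-one | CC(=O)/C=C/C(C)(C)CO | intermediate
3 | (E)-2,6-bis(tert-butyldimethylsilyloxy)-5,5-dimethylhexa-1,3-diene | C=C(O[Si](C)(C)C(C)(C)C)/C=C/C(C)(C)CO[Si](C)(C)C(C)(C)C | intermediate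
4 | (E)-pent-3-en-2-one | C/C=C/C(C)=O | starting material
5 | Diels–Alder adduct, 1-acetyl-2-(side chain)-6-methylcyclohex-3-ene 4-silyl enol ether (1,2-cis; 1,6-trans) | CC(=O)[C@H]1[C@H](C)CC(O[Si](C)(C)C(C)(C)C)=C[C@H]1C(C)(C)CO[Si](C)(C)C(C)(C)C | intermediate
6 | 4-acetyl-2-bromo-5-methyl-3-[1-(TBS-oxy)-2-methylpropan-2-yl]cyclohexan-1-one (Br trans to side chain) | CC(=O)[C@H]1[C@H](C)CC(=O)[C@H](Br)[C@H]1C(C)(C)CO[Si](C)(C)C(C)(C)C | intermediate
7 | trans-bromohydrin of 6 | CC(=O)[C@H]1[C@H](C)C[C@@H](O)[C@H](Br)[C@H]1C(C)(C)CO[Si](C)(C)C(C)(C)C | intermediate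
8 | TBS ether of 7 | CC(=O)[C@H]1[C@H](C)C[C@@H](O[Si](C)(C)C(C)(C)C)[C@H](Br)[C@H]1C(C)(C)CO[Si](C)(C)C(C)(C)C | intermediate
9 | β-silyl carbinol adduct (present as lithium alkoxide; epimers) | COC([Si](C)(C)C)C(C)(O)[C@H]1[C@H](C)C[C@@H](O[Si](C)(C)C(C)(C)C)[C@H](Br)[C@H]1C(C)(C)CO[Si](C)(C)C(C)(C)C | intermediate
10 | methyl enol ether (E/Z) | COC=C(C)[C@H]1[C@H](C)C[C@@H](O[Si](C)(C)C(C)(C)C)[C@H](Br)[C@H]1C(C)(C)CO[Si](C)(C)C(C)(C)C | intermediate
11 | hydroxy aldehyde (C10 epimers) | O=CC(C)[C@H]1[C@H](C)C[C@@H](O[Si](C)(C)C(C)(C)C)[C@H](Br)[C@H]1C(C)(C)CO | intermediate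
12 | chlorohydrin diol (C9/C10 epimers) | OC(CCl)C(C)[C@H]1[C@H](C)C[C@@H](O[Si](C)(C)C(C)(C)C)[C@H](Br)[C@H]1C(C)(C)CO | intermediate
13 | chloromethyl ketone aldehyde (C10 epimers) | O=C(CCl)C(C)[C@H]1[C@H](C)C[C@@H](O[Si](C)(C)C(C)(C)C)[C@H](Br)[C@H]1C(C)(C)C=O | intermediate
14 | 11-bromo-1-(TBS-oxy)-7,8-epoxy-10,11-secolongipinan-9-one (cis-fused bicyclo[5.4.0]undecane; oxirane cis-fused) | O=C1C2OC2C(C)(C)[C@H]3[C@@H](C1C)[C@H](C)C[C@@H](O[Si](C)(C)C(C)(C)C)[C@@H]3Br | intermediate
15 | 1-(TBS-oxy)-7,8-epoxylongipinan-9-one | O=C1C2OC2C(C)(C)[C@H]3[C@@H]4[C@H](C)C[C@@H](O[Si](C)(C)C(C)(C)C)[C@H]3[C@]14C | intermediate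
16 | 1-(TBS-oxy)longipin-8-en-7-ol (C7 epimers) | OC1C(C)(C)[C@H]2[C@@H]3[C@H](C)C[C@@H](O[Si](C)(C)C(C)(C)C)[C@H]2[C@]3(C)C=C1 | intermediate
17 | 1-(TBS-oxy)longipin-8-en-7-one | O=C1C(C)(C)[C@H]2[C@@H]3[C@H](C)C[C@@H](O[Si](C)(C)C(C)(C)C)[C@H]2[C@]3(C)C=C1 | intermediate
18 | 1-(TBS-oxy)longipin-8-en-7-ol (single epimer) | O[C@H]1C(C)(C)[C@H]2[C@@H]3[C@H](C)C[C@@H](O[Si](C)(C)C(C)(C)C)[C@H]2[C@]3(C)C=C1 | intermediate
19 | 7-(PMB-oxy)-1-(TBS-oxy)longipin-8-ene | COc1ccc(CO[C@H]2C(C)(C)[C@H]3[C@@H]4[C@H](C)C[C@@H](O[Si](C)(C)C(C)(C)C)[C@H]3[C@]4(C)C=C2)cc1 | intermediate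
20 | 7-(PMB-oxy)-1-(TBS-oxy)longipinane-8,9-diol | O[C@@H]1[C@@H](OCc2ccc(OC)cc2)C(C)(C)[C@H]2[C@@H]3[C@H](C)C[C@@H](O[Si](C)(C)C(C)(C)C)[C@H]2[C@]3(C)[C@@H]1O | intermediate
21 | angelic acid, (Z)-2-methylbut-2-enoic acid | C/C=C(/C)C(=O)O | starting material
22 | 8,9-bis(angeloyloxy)-7-(PMB-oxy)-1-(TBS-oxy)longipinane | C/C=C(/C)C(=O)O[C@@H]1[C@@H](OCc2ccc(OC)cc2)C(C)(C)[C@H]2[C@@H]3[C@H](C)C[C@@H](O[Si](C)(C)C(C)(C)C)[C@H]2[C@]3(C)[C@@H]1OC(=O)/C(C)=C\C | intermediate
23 | 8,9-bis(angeloyloxy)-7-(PMB-oxy)longipinan-1-ol | C/C=C(/C)C(=O)O[C@@H]1[C@@H](OCc2ccc(OC)cc2)C(C)(C)[C@H]2[C@@H]3[C@H](C)C[C@@H](O)[C@H]2[C@]3(C)[C@@H]1OC(=O)/C(C)=C\C | intermediate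
24 | 8,9-bis(angeloyloxy)-7-(PMB-oxy)longipinan-1-one | C/C=C(/C)C(=O)O[C@@H]1[C@@H](OCc2ccc(OC)cc2)C(C)(C)[C@H]2[C@@H]3[C@H](C)CC(=O)[C@H]2[C@]3(C)[C@@H]1OC(=O)/C(C)=C\C | intermediate
25 | 8,9-bis(angeloyloxy)-7-hydroxylongipinan-1-one | C/C=C(/C)C(=O)O[C@@H]1[C@@H](O)C(C)(C)[C@H]2[C@@H]3[C@H](C)CC(=O)[C@H]2[C@]3(C)[C@@H]1OC(=O)/C(C)=C\C | target

## Step count and risks

Total: 19 steps. Longest linear sequence: 19 steps (1 to 25); 4 and 21 are purchased partners.

**Step 10 (key step).** What may go wrong: after the Darzens closure the hindered C10 enolate may form slowly or react at oxygen, or the basic medium may reopen the seven-membered ring by retro-aldol cleavage before the slow 4-exo displacement. The fallback runs the two ring closures as separate, individually precedented steps. It sets out from 13: LiN(SiMe3)2 (1.05 equiv) in THF at −78 °C with a cold quench should stop at the Darzens product, the bicyclic epoxy ketone bromide 14, which is now isolated. Compound 14 is then cyclized under the thermodynamic enolate conditions used for bridged cyclobutane closures of keto sulfonates and halides (NaH, DMSO, 23 to 50 °C). The route is rejoined at 15. This fallback makes no compound outside the list (F0).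

**Step 3 (Diels–Alder).** What may go wrong: slow cycloaddition and poor facial or endo selectivity because the diene terminus carries a quaternary carbon, with stepwise conjugate addition competing. The fallback uses auxiliary control and sets out from 3. The dienophile is (R)-4-benzyl-3-[(E)-but-2-enoyl]oxazolidin-2-one F1, made from (R)-4-benzyloxazolidin-2-one, n-BuLi and (E)-but-2-enoyl chloride. With Et2AlCl in CH2Cl2 at −78 °C the chelated s-cis imide is shielded on one face by the benzyl group and should give the endo cycloadduct, the N-acyl oxazolidinone F2, with the same configuration at the future C3, C4 and C5. MeNH(OMe)·HCl/AlMe3 converts F2 into the N-methoxy-N-methylamide F3, and MeMgBr converts F3 into the methyl ketone. The route is rejoined at 5.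

**Step 16 (bis-angeloylation).** What may go wrong: incomplete acylation of two hindered neopentyl-type hydroxyls and Z to E isomerization to tiglates under forcing conditions. The fallback builds the Z alkene after acylation and sets out from 20. Both hydroxyls of the diol are esterified with 2-[bis(2,2,2-trifluoroethoxy)phosphoryl]propanoic acid (excess, DCC, DMAP, CH2Cl2) to give the bis(phosphonopropanoate) F4. A Still–Gennari olefination with acetaldehyde (KN(SiMe3)2, 18-crown-6, THF, −78 °C) should then form both (Z)-2-methylbut-2-enoates. The route is rejoined at 22.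

## Further compounds

F0 | step 10 | none | none
F1 | step 3 | (R)-4-benzyl-3-[(E)-but-2-enoyl]oxazolidin-2-one | C/C=C/C(=O)N1[C@H](Cc2ccccc2)COC1=O
F2 | step 3 | N-acyl oxazolidinone cycloadduct (same ring configuration as 5) | O=C1OC[C@@H](Cc2ccccc2)N1C(=O)[C@H]1[C@H](C)CC(O[Si](C)(C)C(C)(C)C)=C[C@H]1C(C)(C)CO[Si](C)(C)C(C)(C)C
F3 | step 3 | N-methoxy-N-methylamide corresponding to 5 | CON(C)C(=O)[C@H]1[C@H](C)CC(O[Si](C)(C)C(C)(C)C)=C[C@H]1C(C)(C)CO[Si](C)(C)C(C)(C)C
F4 | step 16 | 8,9-bis{2-[bis(2,2,2-trifluoroethoxy)phosphoryl]propanoyloxy}-7-(PMB-oxy)-1-(TBS-oxy)longipinane | CC(C(=O)O[C@@H]1[C@@H](OCc2ccc(OC)cc2)C(C)(C)[C@H]2[C@@H]3[C@H](C)C[C@@H](O[Si](C)(C)C(C)(C)C)[C@H]2[C@]3(C)[C@@H]1OC(=O)C(C)P(=O)(OCC(F)(F)F)OCC(F)(F)F)P(=O)(OCC(F)(F)F)OCC(F)(F)F
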